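**Retrosynthetic overview**
1. Target ⇐ its 5-O-allyl ether. The allyl group outlives acid, DDQ, NaOH, dithionite and methylation, and is removed last by palladium catalysis without touching the prenyl alkene.
2. Tetramethoxybenzene core ⇐ reductive methylation of a 2,5-dimethoxy-3,6-bis(indol-3-yl)-1,4-benzoquinone ⇐ dihydroxyquinone ⇐ 2,5-dichloro-3,6-bis(indol-3-yl)quinone (Cl → OH → OMe).
3. Key C–C bonds: two successive acid-promoted Michael additions of indole C3 to 2,5-dichloro-1,4-benzoquinone, each followed by DDQ re-oxidation. 5-(Allyloxy)indole goes on first, then 6-prenylindole; this second addition joins the two halves.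
4. Fragments: 5-(allyloxy)indole from 5-hydroxyindole; 6-prenylindole from 6-bromoindole (N-TIPS, Br/Li exchange, prenyl bromide, TBAF).
5. Ring order: no ring is built. Both indoles and the six-membered carbocycle are bought; the central ring travels as a quinone and becomes the benzene ring in the reductive methylation.

Assumption: the target SMILES has no stereocentre and no stereogenic double bond, so the compound is achiral and the route needs no stereocontrol.

**Route**

Step 1
Reactants: 1 1H-indol-5-ol (5-hydroxyindole)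
Product: 2 5-(allyloxy)-1H-indole
Conditions: allyl bromide (1.1 equiv), K2CO3 (1.5 equiv), acetone, reflux, N2
Reagents that add atoms: allyl bromide, C=CCBr
Why: Williamson ether synthesis in which K2CO3 deprotonates the phenol (pKa about 10) but not the indole N–H (pKa about 17), so only O-allylation occurs.

Step 2
Reactants: 3 6-bromo-1H-indole
Product: 4 6-bromo-1-(triisopropylsilyl)-1H-indole
Conditions: NaH (1.2 equiv), THF, 0 °C; then TIPSCl (1.1 equiv), 0 °C → rt
Reagents that add atoms: triisopropylsilyl chloride, CC(C)[Si](Cl)(C(C)C)C(C)C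
Why: N-silylation of the sodium indolide removes the acidic N–H and the bulky TIPS group shields C2 from lithiation in the next step.

Step 3
Reactants: 4 6-bromo-1-(triisopropylsilyl)-1H-indole; 5 1-bromo-3-methylbut-2-ene (prenyl bromide)
Product: 7 6-(3-methylbut-2-en-1-yl)-1-(triisopropylsilyl)-1H-indole, via 6-lithio-1-(triisopropylsilyl)-1H-indole 6 (not isolated)
Conditions: t-BuLi (2.05 equiv), THF, −78 °C, 30 min; then 5 (1.3 equiv), −78 °C → rt
Reagents that add atoms: none
Why: Bromine–lithium exchange is fast at −78 °C, and the aryllithium undergoes direct SN2 alkylation at the unhindered primary carbon of prenyl bromide to give the linear prenyl arene.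

Step 4
Reactants: 7 6-(3-methylbut-2-en-1-yl)-1-(triisopropylsilyl)-1H-indole
Product: 8 6-(3-methylbut-2-en-1-yl)-1H-indole (6-prenylindole)
Conditions: TBAF (1.1 equiv), THF, 0 °C → rt
Reagents that add atoms: none
Why: Fluoride-driven N-desilylation (strong Si–F bond) frees the indole so that C3 is nucleophilic again, and leaves the prenyl alkene untouched.

Step 5
Reactants: 2 5-(allyloxy)-1H-indole; 9 2,5-dichloro-1,4-benzoquinone
Product: 11 3-[5-(allyloxy)-1H-indol-3-yl]-2,5-dichloro-1,4-benzoquinone, via indolyl-dichlorohydroquinone 10 (not isolated)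
Conditions: conc. HCl (cat.), THF, rt, 12 h; then DDQ (1.0 equiv), rt, 30 min
Reagents that add atoms: none
Why: Acid-promoted Michael addition of the enamine-like indole C3 to the unsubstituted C–H position of the protonated quinone gives the hydroquinone after tautomerisation, which DDQ dehydrogenates back to the quinone.

Step 6
Reactants: 11 3-[5-(allyloxy)-1H-indol-3-yl]-2,5-dichloro-1,4-benzoquinone; 8 6-(3-methylbut-2-en-1-yl)-1H-indole
Product: 13 3-[5-(allyloxy)-1H-indol-3-yl]-2,5-dichloro-6-[6-(3-methylbut-2-en-1-yl)-1H-indol-3-yl]-1,4-benzoquinone, via bis(indolyl)dichlorohydroquinone 12 (not isolated)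
Conditions: 8 (1.2 equiv), AcOH, rt → 40 °C, 24–48 h, N2; then DDQ (1.0 equiv), THF, 0 °C → rt
Reagents that add atoms: none
Why: A second Michael addition, promoted by acetic acid (mild enough for the prenyl alkene), can only take the single remaining C–H carbon of the quinone, para to the first indole, and brief DDQ treatment re-oxidises the hydroquinone.

Step 7
Reactants: 13 3-[5-(allyloxy)-1H-indol-3-yl]-2,5-dichloro-6-[6-(3-methylbut-2-en-1-yl)-1H-indol-3-yl]-1,4-benzoquinone
Product: 14 3-[5-(allyloxy)-1H-indol-3-yl]-2,5-dihydroxy-6-[6-(3-methylbut-2-en-1-yl)-1H-indol-3-yl]-1,4-benzoquinone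
Conditions: 10% aq NaOH, MeOH, reflux, 2 h; then 1 M HCl, 0 °C, to pH 2
Reagents that add atoms: sodium hydroxide (aqueous), [Na+].[OH-]
Why: Both vinylogous acid chlorides undergo addition–elimination with hydroxide to give the resonance-stabilised dihydroxyquinone dianion, which is protonated on work-up; the allyl ether and prenyl group are inert to base.

Step 8
Reactants: 14 3-[5-(allyloxy)-1H-indol-3-yl]-2,5-dihydroxy-6-[6-(3-methylbut-2-en-1-yl)-1H-indol-3-yl]-1,4-benzoquinone
Product: 15 3-[5-(allyloxy)-1H-indol-3-yl]-2,5-dimethoxy-6-[6-(3-methylbut-2-en-1-yl)-1H-indol-3-yl]-1,4-benzoquinone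
Conditions: Me2SO4 (3 equiv), K2CO3 (3 equiv), acetone, reflux, 4 h
Reagents that add atoms: dimethyl sulfate, COS(=O)(=O)OC
Why: The hydroxyquinone OH groups are vinylogous carboxylic acids, fully ionised by K2CO3 and O-methylated by dimethyl sulfate, while the far less acidic indole N–H groups stay unalkylated.

Step 9
Reactants: 15 3-[5-(allyloxy)-1H-indol-3-yl]-2,5-dimethoxy-6-[6-(3-methylbut-2-en-1-yl)-1H-indol-3-yl]-1,4-benzoquinone
Product: 17 5-(allyloxy)-3-{2,3,5,6-tetramethoxy-4-[6-(3-methylbut-2-en-1-yl)-1H-indol-3-yl]phenyl}-1H-indole, via bis(indolyl)dimethoxyhydroquinone 16 (not isolated)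
Conditions: Na2S2O4 (5 equiv), THF/H2O, rt, Ar; then Me2SO4 (4 equiv), K2CO3 (6 equiv), acetone, reflux, Ar
Reagents that add atoms: dimethyl sulfate, COS(=O)(=O)OC
Why: Dithionite reduces the quinone to the hydroquinone, whose two phenols are methylated under air-free Williamson conditions (K2CO3 is too weak to deprotonate the indole N–H), which fixes the central ring as the tetramethoxybenzene.

Step 10
Reactants: 17 5-(allyloxy)-3-{2,3,5,6-tetramethoxy-4-[6-(3-methylbut-2-en-1-yl)-1H-indol-3-yl]phenyl}-1H-indole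
Product: 18 3-{2,3,5,6-tetramethoxy-4-[6-(3-methylbut-2-en-1-yl)-1H-indol-3-yl]phenyl}-1H-indol-5-ol (target)
Conditions: Pd(PPh3)4 (5 mol%), morpholine (5 equiv), degassed THF, rt
Reagents that add atoms: none
Why: In a Tsuji–Trost-type deallylation, zerovalent palladium ionises the aryl allyl ether to a π-allylpalladium complex and the phenoxide, and morpholine captures the allyl group; the unactivated prenyl alkene and the methyl ethers do not react.

**Compound list**
1 | 1H-indol-5-ol (5-hydroxyindole) | Oc1ccc2[nH]ccc2c1 | starting material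
2 | 5-(allyloxy)-1H-indole | C=CCOc1ccc2[nH]ccc2c1 | intermediate
3 | 6-bromo-1H-indole | Brc1ccc2cc[nH]c2c1 | starting material
4 | 6-bromo-1-(triisopropylsilyl)-1H-indole | CC(C)[Si](C(C)C)(C(C)C)n1ccc2ccc(Br)cc21 | intermediate
5 | 1-bromo-3-methylbut-2-ene (prenyl bromide) | CC(C)=CCBr | starting material
6 | 6-lithio-1-(triisopropylsilyl)-1H-indole (not isolated) | [Li]c1ccc2ccn([Si](C(C)C)(C(C)C)C(C)C)c2c1 | intermediate
7 | 6-(3-methylbut-2-en-1-yl)-1-(triisopropylsilyl)-1H-indole | CC(C)=CCc1ccc2ccn([Si](C(C)C)(C(C)C)C(C)C)c2c1 | intermediate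
8 | 6-(3-methylbut-2-en-1-yl)-1H-indole (6-prenylindole) | CC(C)=CCc1ccc2cc[nH]c2c1 | intermediate
9 | 2,5-dichloro-1,4-benzoquinone | O=C1C=C(Cl)C(=O)C=C1Cl | starting material
10 | 3-[5-(allyloxy)-1H-indol-3-yl]-2,5-dichlorobenzene-1,4-diol (not isolated) | C=CCOc1ccc2[nH]cc(-c3c(O)c(Cl)cc(O)c3Cl)c2c1 | intermediate
11 | 3-[5-(allyloxy)-1H-indol-3-yl]-2,5-dichloro-1,4-benzoquinone | C=CCOc1ccc2[nH]cc(C3=C(Cl)C(=O)C=C(Cl)C3=O)c2c1 | intermediate
12 | 3-[5-(allyloxy)-1H-indol-3-yl]-2,5-dichloro-6-[6-(3-methylbut-2-en-1-yl)-1H-indol-3-yl]benzene-1,4-diol (not isolated) | C=CCOc1ccc2[nH]cc(-c3c(O)c(Cl)c(-c4c[nH]c5cc(CC=C(C)C)ccc45)c(O)c3Cl)c2c1 | intermediate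
13 | 3-[5-(allyloxy)-1H-indol-3-yl]-2,5-dichloro-6-[6-(3-methylbut-2-en-1-yl)-1H-indol-3-yl]-1,4-benzoquinone | C=CCOc1ccc2[nH]cc(C3=C(Cl)C(=O)C(c4c[nH]c5cc(CC=C(C)C)ccc45)=C(Cl)C3=O)c2c1 | intermediate
14 | 3-[5-(allyloxy)-1H-indol-3-yl]-2,5-dihydroxy-6-[6-(3-methylbut-2-en-1-yl)-1H-indol-3-yl]-1,4-benzoquinone | C=CCOc1ccc2[nH]cc(C3=C(O)C(=O)C(c4c[nH]c5cc(CC=C(C)C)ccc45)=C(O)C3=O)c2c1 | intermediate
15 | 3-[5-(allyloxy)-1H-indol-3-yl]-2,5-dimethoxy-6-[6-(3-methylbut-2-en-1-yl)-1H-indol-3-yl]-1,4-benzoquinone | C=CCOc1ccc2[nH]cc(C3=C(OC)C(=O)C(c4c[nH]c5cc(CC=C(C)C)ccc45)=C(OC)C3=O)c2c1 | intermediate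
16 | 3-[5-(allyloxy)-1H-indol-3-yl]-2,5-dimethoxy-6-[6-(3-methylbut-2-en-1-yl)-1H-indol-3-yl]benzene-1,4-diol (not isolated) | C=CCOc1ccc2[nH]cc(-c3c(OC)c(O)c(-c4c[nH]c5cc(CC=C(C)C)ccc45)c(OC)c3O)c2c1 | intermediate
17 | 5-(allyloxy)-3-{2,3,5,6-tetramethoxy-4-[6-(3-methylbut-2-en-1-yl)-1H-indol-3-yl]phenyl}-1H-indole | C=CCOc1ccc2[nH]cc(-c3c(OC)c(OC)c(-c4c[nH]c5cc(CC=C(C)C)ccc45)c(OC)c3OC)c2c1 | intermediate
18 | 3-{2,3,5,6-tetramethoxy-4-[6-(3-methylbut-2-en-1-yl)-1H-indol-3-yl]phenyl}-1H-indol-5-ol (achiral) | COc1c(OC)c(-c2c[nH]c3ccc(O)cc23)c(OC)c(OC)c1-c1c[nH]c2cc(CC=C(C)C)ccc12 | target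

**Totals**
Total step count: 10.
Longest linear sequence: 8 steps (from 3 through steps 2, 3, 4, 6, 7, 8, 9 and 10).

**Three steps most likely to fail, with fallbacks**

Step 6 (second Michael addition). The indolyl-substituted quinone 11 is a weaker and more hindered acceptor than 9, so conversion may be low. The fallback sets out from 2 and comes back to the route at 14. It replaces conjugate addition/re-oxidation by base-mediated addition–elimination on commercial tetrabromo-1,4-benzoquinone (bromanil), which keeps the quinone oxidation level and needs no DDQ. Compound 2 with bromanil and Cs2CO3 in MeCN at rt gives 2,3,5-tribromo-6-[5-(allyloxy)-1H-indol-3-yl]-1,4-benzoquinone F1. Indole 8 is then added under the same conditions and displaces the bromide para to the first indole (the position not deactivated by vinylogous donation from that indole), giving 2,5-dibromo-3-[5-(allyloxy)-1H-indol-3-yl]-6-[6-(3-methylbut-2-en-1-yl)-1H-indol-3-yl]-1,4-benzoquinone F2. Aqueous NaOH in MeOH at reflux then replaces both bromides by hydroxyl and gives 14.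

Step 3 (Br/Li exchange and prenylation). Wurtz-type coupling, protonation of the aryllithium, or some attack at the tertiary end of the allyl system could lower the yield. The fallback sets out from 3 and comes back to the route at 8, bypassing steps 2 to 4. It is a Stille coupling of unprotected 6-bromoindole 3 with tributyl(3-methylbut-2-en-1-yl)stannane, Pd(PPh3)4 (5 mol%) and LiCl in DMF at 100 °C. Transfer of the allyl group from tin through palladium gives the linear prenyl arene 8 directly. No compound outside the compound list is made on this way (entry: none F0).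

Step 9 (reductive methylation). Hydroquinone 16 is air-sensitive, its hydroxyls are flanked by OMe and indolyl groups, and forcing the methylation risks N-methylation. The fallback sets out from 15 and comes back to the route at 17. Both indole nitrogens are first masked: Boc2O and DMAP (cat.) in MeCN at rt give di-tert-butyl carbamate-protected quinone, 1-Boc-5-(allyloxy)indol-3-yl/1-Boc-6-prenylindol-3-yl 2,5-dimethoxy-1,4-benzoquinone F3. Na2S2O4 in THF/H2O reduces it to the corresponding bis-N-Boc dimethoxyhydroquinone F4, which is not isolated. Strong methylation (MeI, Cs2CO3, DMF, rt, Ar) is now possible and gives the bis-N-Boc tetramethoxybenzene F5. Catalytic NaOMe in MeOH/THF at rt removes both indole carbamates and gives 17.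

**Further compounds**
F1 | step 6 | 2,3,5-tribromo-6-[5-(allyloxy)-1H-indol-3-yl]-1,4-benzoquinone | C=CCOc1ccc2[nH]cc(C3=C(Br)C(=O)C(Br)=C(Br)C3=O)c2c1
F2 | step 6 | 2,5-dibromo-3-[5-(allyloxy)-1H-indol-3-yl]-6-[6-(3-methylbut-2-en-1-yl)-1H-indol-3-yl]-1,4-benzoquinone | C=CCOc1ccc2[nH]cc(C3=C(Br)C(=O)C(c4c[nH]c5cc(CC=C(C)C)ccc45)=C(Br)C3=O)c2c1
F0 | step 3 | none | none
F3 | step 9 | 3-[5-(allyloxy)-1-(tert-butoxycarbonyl)indol-3-yl]-6-[1-(tert-butoxycarbonyl)-6-(3-methylbut-2-en-1-yl)indol-3-yl]-2,5-dimethoxy-1,4-benzoquinone | C=CCOc1ccc2c(c1)c(C1=C(OC)C(=O)C(c3cn(C(=O)OC(C)(C)C)c4cc(CC=C(C)C)ccc34)=C(OC)C1=O)cn2C(=O)OC(C)(C)C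
F4 | step 9 | 3-[5-(allyloxy)-1-(tert-butoxycarbonyl)indol-3-yl]-6-[1-(tert-butoxycarbonyl)-6-(3-methylbut-2-en-1-yl)indol-3-yl]-2,5-dimethoxybenzene-1,4-diol (not isolated) | C=CCOc1ccc2c(c1)c(-c1c(OC)c(O)c(-c3cn(C(=O)OC(C)(C)C)c4cc(CC=C(C)C)ccc34)c(OC)c1O)cn2C(=O)OC(C)(C)C
F5 | step 9 | tert-butyl 5-(allyloxy)-3-{4-[1-(tert-butoxycarbonyl)-6-(3-methylbut-2-en-1-yl)indol-3-yl]-2,3,5,6-tetramethoxyphenyl}indole-1-carboxylate | C=CCOc1ccc2c(c1)c(-c1c(OC)c(OC)c(-c3cn(C(=O)OC(C)(C)C)c4cc(CC=C(C)C)ccc34)c(OC)c1OC)cn2C(=O)OC(C)(C)C
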